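**Retrosynthetic overview**
1. Target 20 ⇐ neutral phenol-acetate hydrolysis and double Dess–Martin oxidation (C5, C12) of triol 18.
2. 18 ⇐ C1–C2 bond: benzyl bromide 16 plus the alkenylalane from terminal alkyne 13; the methylalumination brings the C3 methyl and fixes the 2E alkene.
3. 13 ⇐ C4–C5 bond: zinc propargylation of enal 10; 10 ⇐ C12–C13 bond: (E)-alkenylzinc from alkyne 5 plus aldehyde 4.
4. 4 ⇐ organocatalytic enantioselective transfer hydrogenation/protonation of dienal 3 (sets C11, the only stereocentre); 3 ⇐ geranyl acetate 1, which supplies C5–C12 and the 6E alkene.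
5. No ring is formed; the arene is bought as 4-methoxy-3,5-dimethylphenol 14.

Chain atoms are numbered C1–C16 as in the target's hexadecatriene chain (C1 = benzylic CH2).
Assumption: 4-methoxy-3,5-dimethylphenol (14) is taken as a catalogue compound.
Assumption: the two enantiomers of the catalyst of step 2 are equally accessible; the one that gives the R aldehyde is used.

**Route**

Step 1
Reactants: 1 geranyl acetate, (2E)-3,7-dimethylocta-2,6-dien-1-yl acetate
Product: 3 (2E,6E)-3,7-dimethyl-8-oxoocta-2,6-dien-1-yl acetate, via 8-hydroxygeranyl acetate 2 (not isolated)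
Conditions: SeO2 (0.1 equiv), t-BuOOH (3 equiv), salicylic acid (0.1 equiv), CH2Cl2, rt; filter, then MnO2 (10 equiv), CH2Cl2, rt
Reagents that add atoms: tert-butyl hydroperoxide CC(C)(C)OO, its oxygen passed on by the catalyst SeO2 O=[Se]=O
Why: Catalytic SeO2/t-BuOOH allylic oxidation (ene reaction then [2,3]-shift) attacks the E-methyl group of the electron-richer terminal alkene selectively, and MnO2 then takes the allylic alcohol to the (E)-enal without touching the acetate or either alkene geometry.

Step 2
Reactants: 3 (2E,6E)-3,7-dimethyl-8-oxoocta-2,6-dien-1-yl acetate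
Product: 4 (2E,7R)-3,7-dimethyl-8-oxooct-2-en-1-yl acetate
Conditions: H2NCH(t-Bu)CH2NEt2·TfOH (20 mol %, the enantiomer that delivers (R)-4), diethyl 2,6-dimethyl-1,4-dihydropyridine-3,5-dicarboxylate (1.2 equiv), CHCl3, 0 °C; used at once
Reagents that add atoms: none
Why: Proposed new method: the primary amine condenses with the α-branched enal to an s-trans iminium ion, the Hantzsch ester delivers hydride to the unhindered β-carbon (C6), and the single enamine geometry so formed is protonated at C7 on one face by the catalyst's own ammonium N–H before it can equilibrate, which sets the R centre; the closest known reactions are the iminium-catalysed Hantzsch-ester transfer hydrogenation of β,β-disubstituted enals (stereocentre from the hydride step) and the primary–tertiary diamine-catalysed conjugate addition/enantioselective enamine protonation of α-substituted acroleins (stereocentre from the proton step), which have not been shown merged on an α-methyl-β-alkyl enal; the isolated trisubstituted alkene and the acetate are inert.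

Step 3
Reactants: 4 (2E,7R)-3,7-dimethyl-8-oxooct-2-en-1-yl acetate; 5 trimethyl[(2-methylbut-3-yn-2-yl)oxy]silane
Product: 9 (2E,7R,9E)-3,7,11-trimethyldodeca-2,9-diene-1,8,11-triol (C8 epimers), via alkenylzirconocene chloride 6 (not isolated), via alkenyl(methyl)zinc 7 (not isolated), via silyl ether acetate 8 (not isolated)
Conditions: 5, Cp2Zr(H)Cl, CH2Cl2, rt; Me2Zn, −65 °C; 4, −65 to 0 °C; H2O work-up; crude, K2CO3 (0.2 equiv), MeOH, rt
Reagents that add atoms: none
Why: Hydrozirconation is syn and puts Zr on the terminal carbon, Zr-to-Zn transmetalation gives an (E)-alkenylzinc that adds 1,2 to the aldehyde without attacking the acetate or epimerising the α-centre (alkenylzirconocene/zinc aldehyde addition), and catalytic K2CO3 in MeOH then methanolyses the acetate and the TMS ether; the new carbinol centre (target C12) is an epimer mixture that step 9 erases.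

Step 4
Reactants: 9 (2E,7R,9E)-3,7,11-trimethyldodeca-2,9-diene-1,8,11-triol
Product: 10 (2E,7R,9E)-8,11-dihydroxy-3,7,11-trimethyldodeca-2,9-dienal (C8 epimers)
Conditions: TEMPO (0.1 equiv), PhI(OAc)2 (1.1 equiv), CH2Cl2, 0 °C to rt
Reagents that add atoms: none
Why: The TEMPO/PhI(OAc)2 oxoammonium oxidation is strongly selective for the unhindered primary allylic alcohol over the hindered secondary and the tertiary alcohol and gives the (E)-enal without alkene isomerisation.

Step 5
Reactants: 10 (2E,7R,9E)-8,11-dihydroxy-3,7,11-trimethyldodeca-2,9-dienal; 11 propargyl bromide (3-bromoprop-1-yne)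
Product: 13 (3E,6R,10E)-2,6,10-trimethylpentadeca-3,10-dien-14-yne-2,5,12-triol (C5 and C12 epimers), via allenylzinc bromide 12 (not isolated)
Conditions: Zn dust (3 equiv), 11 (2 equiv), THF, 0 °C to rt
Reagents that add atoms: none
Why: Zinc Barbier propargylation: the allenylzinc bromide formed in situ adds 1,2 to the aldehyde through an SE2' transition state to give the homopropargylic alcohol and tolerates the free hydroxyls; the new carbinol centre (target C5) is an epimer mixture that step 9 erases.

Step 6
Reactants: 14 4-methoxy-3,5-dimethylphenol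
Product: 15 4-methoxy-3,5-dimethylphenyl acetate
Conditions: Ac2O, pyridine, CH2Cl2, rt
Reagents that add atoms: acetic anhydride CC(=O)OC(C)=O
Why: Standard O-acetylation; the acetate tempers the ring for the radical bromination and masks the phenol through steps 8 and 9.

Step 7
Reactants: 15 4-methoxy-3,5-dimethylphenyl acetate
Product: 16 3-(bromomethyl)-4-methoxy-5-methylphenyl acetate
Conditions: NBS (1.0 equiv), AIBN (5 mol %), PhCF3, 80 °C
Reagents that add atoms: N-bromosuccinimide O=C1CCC(=O)N1Br
Why: Wohl–Ziegler benzylic bromination: the two methyl groups are equivalent so one equivalent of NBS gives the monobromide, and ring bromination is disfavoured because both free ring positions are meta to OMe and the phenol is acylated.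

Step 8
Reactants: 13 (3E,6R,10E)-2,6,10-trimethylpentadeca-3,10-dien-14-yne-2,5,12-triol; 16 3-(bromomethyl)-4-methoxy-5-methylphenyl acetate
Product: 18 3-[(2E,6E,11R,13E)-5,12,15-trihydroxy-3,7,11,15-tetramethylhexadeca-2,6,13-trien-1-yl]-4-methoxy-5-methylphenyl acetate (C5 and C12 epimers), via alkenylalane 17 (not isolated)
Conditions: Me3Al (6 equiv), Cp2ZrCl2 (1 equiv), CH2Cl2, 0 °C to rt; then 16 (1.3 equiv), Pd(PPh3)4 (5 mol %), THF, rt; H2O work-up
Reagents that add atoms: trimethylaluminium C[Al](C)C
Why: Negishi Zr-catalysed methylalumination adds CH3 and Al syn across the terminal alkyne with CH3 on the internal carbon (the three hydroxyls ride along as aluminium alkoxides), and Pd-catalysed cross-coupling of the alkenylalane with the benzyl bromide then forms the C1–C2 bond with retention, which fixes the 2E alkene.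

Step 9
Reactants: 18 3-[(2E,6E,11R,13E)-5,12,15-trihydroxy-3,7,11,15-tetramethylhexadeca-2,6,13-trien-1-yl]-4-methoxy-5-methylphenyl acetate
Product: 19 3-[(2E,6E,11R,13E)-15-hydroxy-3,7,11,15-tetramethyl-5,12-dioxohexadeca-2,6,13-trien-1-yl]-4-methoxy-5-methylphenyl acetate
Conditions: Dess–Martin periodinane (3 equiv), pyridine, CH2Cl2, 0 °C to rt
Reagents that add atoms: none
Why: Dess–Martin oxidation turns both secondary allylic carbinols into ketones under buffered, non-enolising conditions, leaves the tertiary alcohol alone and preserves the β,γ-alkene position and the C11 configuration; the phenol stays acetylated because hypervalent iodine would oxidise a free 4-methoxyphenol.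

Step 10
Reactants: 19 3-[(2E,6E,11R,13E)-15-hydroxy-3,7,11,15-tetramethyl-5,12-dioxohexadeca-2,6,13-trien-1-yl]-4-methoxy-5-methylphenyl acetate
Product: 20 (2E,6E,11R,13E)-15-hydroxy-1-(5-hydroxy-2-methoxy-3-methylphenyl)-3,7,11,15-tetramethylhexadeca-2,6,13-triene-5,12-dione
Conditions: NH4OAc (8 equiv), MeOH/H2O 4:1, rt
Reagents that add atoms: none
Why: Ammonium-acetate-mediated hydrolysis of a phenolic acetate at neutral pH frees the phenol without base, so the C4 methylene is not enolised (no alkene migration into conjugation) and C11 is not epimerised.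

**Compound list**
1 | geranyl acetate, (2E)-3,7-dimethylocta-2,6-dien-1-yl acetate | CC(C)=CCC/C(C)=C/COC(C)=O | starting material
2 | (2E,6E)-8-hydroxy-3,7-dimethylocta-2,6-dien-1-yl acetate (8-hydroxygeranyl acetate) | OC/C(C)=C/CC/C(C)=C/COC(C)=O | intermediate
3 | (2E,6E)-3,7-dimethyl-8-oxoocta-2,6-dien-1-yl acetate | O=C/C(C)=C/CC/C(C)=C/COC(C)=O | intermediate
4 | (2E,7R)-3,7-dimethyl-8-oxooct-2-en-1-yl acetate | O=C[C@H](C)CCC/C(C)=C/COC(C)=O | intermediate
5 | trimethyl[(2-methylbut-3-yn-2-yl)oxy]silane | C#CC(C)(C)O[Si](C)(C)C | starting material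
6 | chlorobis(cyclopentadienyl)[(1E)-3-methyl-3-(trimethylsilyloxy)but-1-en-1-yl]zirconium | C[Si](C)(C)OC(C)(C)/C=C/[Zr](Cl)(C1C=CC=C1)C1C=CC=C1 | intermediate
7 | methyl[(1E)-3-methyl-3-(trimethylsilyloxy)but-1-en-1-yl]zinc | C[Zn]/C=C/C(C)(C)O[Si](C)(C)C | intermediate
8 | (2E,7R,9E)-8-hydroxy-3,7,11-trimethyl-11-(trimethylsilyloxy)dodeca-2,9-dien-1-yl acetate (C8 epimers) | CC(=O)OC/C=C(\C)CCC[C@@H](C)C(O)/C=C/C(C)(C)O[Si](C)(C)C | intermediate
9 | (2E,7R,9E)-3,7,11-trimethyldodeca-2,9-diene-1,8,11-triol (C8 epimers) | OC/C=C(\C)CCC[C@@H](C)C(O)/C=C/C(C)(C)O | intermediate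
10 | (2E,7R,9E)-8,11-dihydroxy-3,7,11-trimethyldodeca-2,9-dienal (C8 epimers) | O=C/C=C(\C)CCC[C@@H](C)C(O)/C=C/C(C)(C)O | intermediate
11 | propargyl bromide (3-bromoprop-1-yne) | C#CCBr | starting material
12 | allenylzinc bromide (propa-1,2-dien-1-ylzinc bromide) | C=C=C[Zn]Br | intermediate
13 | (3E,6R,10E)-2,6,10-trimethylpentadeca-3,10-dien-14-yne-2,5,12-triol (C5 and C12 epimers) | C#CCC(O)/C=C(\C)CCC[C@@H](C)C(O)/C=C/C(C)(C)O | intermediate
14 | 4-methoxy-3,5-dimethylphenol | COc1c(C)cc(O)cc1C | starting material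
15 | 4-methoxy-3,5-dimethylphenyl acetate | COc1c(C)cc(OC(C)=O)cc1C | intermediate
16 | 3-(bromomethyl)-4-methoxy-5-methylphenyl acetate | COc1c(C)cc(OC(C)=O)cc1CBr | intermediate
17 | (E)-alkenyl(dimethyl)alane of 13 after syn methylalumination, hydroxyls as dimethylaluminium alkoxides | C[Al](C)/C=C(\C)CC(O[Al](C)C)/C=C(\C)CCC[C@@H](C)C(O[Al](C)C)/C=C/C(C)(C)O[Al](C)C | intermediate
18 | 3-[(2E,6E,11R,13E)-5,12,15-trihydroxy-3,7,11,15-tetramethylhexadeca-2,6,13-trien-1-yl]-4-methoxy-5-methylphenyl acetate (C5 and C12 epimers) | COc1c(C)cc(OC(C)=O)cc1C/C=C(\C)CC(O)/C=C(\C)CCC[C@@H](C)C(O)/C=C/C(C)(C)O | intermediate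
19 | 3-[(2E,6E,11R,13E)-15-hydroxy-3,7,11,15-tetramethyl-5,12-dioxohexadeca-2,6,13-trien-1-yl]-4-methoxy-5-methylphenyl acetate | COc1c(C)cc(OC(C)=O)cc1C/C=C(\C)CC(=O)/C=C(\C)CCC[C@@H](C)C(=O)/C=C/C(C)(C)O | intermediate
20 | (2E,6E,11R,13E)-15-hydroxy-1-(5-hydroxy-2-methoxy-3-methylphenyl)-3,7,11,15-tetramethylhexadeca-2,6,13-triene-5,12-dione | COc1c(C)cc(O)cc1C/C=C(\C)CC(=O)/C=C(\C)CCC[C@@H](C)C(=O)/C=C/C(C)(C)O | target

**Step count and risks**
Total steps: 10 (8 on the main chain, 2 for the benzyl bromide). Longest linear sequence: 8 steps (1, 2, 3, 4, 5, 8, 9, 10) from geranyl acetate.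

The three steps most likely to fail:

Step 2 (the proposed new reaction). Risks are low enantioselectivity if the enamine geometry leaks before protonation, loss of catalyst by reductive amination with the product aldehyde, and erosion of ee on standing. The ee is read on an aliquot after NaBH4 reduction. The fallback uses known chemistry and sets out from compound 2, isolated by leaving out the MnO2 stage of step 1. Hydroxyl-directed asymmetric hydrogenation with Ru(OAc)2[(R)-BINAP] under H2 in MeOH (ligand antipode chosen for R) reduces only the allylic-alcohol alkene and gives (2E,7R)-8-hydroxy-3,7-dimethyloct-2-en-1-yl acetate F1. TEMPO/PhI(OAc)2 oxidation of F1 then gives 4, where it comes back to the route.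

Step 8 (one-pot methylalumination and benzyl coupling on an unprotected triol). Risks are sluggish carbometalation of the tris-alkoxide and methyl transfer to the benzyl bromide from excess Me3Al. The fallback sets out from 13 and inverts the polarity of the coupling. The same methylalumination is quenched with I2 to give (3E,6R,10E,14E)-15-iodo-2,6,10,14-tetramethylpentadeca-3,10,14-triene-2,5,12-triol F2, which is isolated. Separately 16 is inserted with Zn dust/LiCl in THF to give {[5-(acetyloxy)-2-methoxy-3-methylphenyl]methyl}zinc bromide F3. Negishi coupling of F2 with F3 (Pd(OAc)2, SPhos, THF, slow addition, tolerant of free hydroxyls) gives 18, where it comes back to the route.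

Step 10 (unmasking the phenol on the bis-enone). Risks are slow hydrolysis, migration of the C2 alkene into conjugation and epimerisation at C11 if conditions drift basic. The fallback sets out from 18 and changes the protecting group before any ketone exists. K2CO3 in MeOH gives 3-[(2E,6E,11R,13E)-5,12,15-trihydroxy-3,7,11,15-tetramethylhexadeca-2,6,13-trien-1-yl]-4-methoxy-5-methylphenol F4. TBSCl/Et3N in CH2Cl2 at 0 °C silylates only the phenol to give (2E,6E,11R,13E)-1-{5-[(tert-butyldimethylsilyl)oxy]-2-methoxy-3-methylphenyl}-3,7,11,15-tetramethylhexadeca-2,6,13-triene-5,12,15-triol F5. Dess–Martin oxidation gives (2E,6E,11R,13E)-1-{5-[(tert-butyldimethylsilyl)oxy]-2-methoxy-3-methylphenyl}-15-hydroxy-3,7,11,15-tetramethylhexadeca-2,6,13-triene-5,12-dione F6. HF·pyridine in THF at 0 °C then gives 20 under non-basic conditions.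

**Further compounds**
F1 | step 2 | (2E,7R)-8-hydroxy-3,7-dimethyloct-2-en-1-yl acetate | OC[C@H](C)CCC/C(C)=C/COC(C)=O
F2 | step 8 | (3E,6R,10E,14E)-15-iodo-2,6,10,14-tetramethylpentadeca-3,10,14-triene-2,5,12-triol (C5 and C12 epimers) | I/C=C(\C)CC(O)/C=C(\C)CCC[C@@H](C)C(O)/C=C/C(C)(C)O
F3 | step 8 | {[5-(acetyloxy)-2-methoxy-3-methylphenyl]methyl}zinc bromide | COc1c(C)cc(OC(C)=O)cc1C[Zn]Br
F4 | step 10 | 3-[(2E,6E,11R,13E)-5,12,15-trihydroxy-3,7,11,15-tetramethylhexadeca-2,6,13-trien-1-yl]-4-methoxy-5-methylphenol | COc1c(C)cc(O)cc1C/C=C(\C)CC(O)/C=C(\C)CCC[C@@H](C)C(O)/C=C/C(C)(C)O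
F5 | step 10 | (2E,6E,11R,13E)-1-{5-[(tert-butyldimethylsilyl)oxy]-2-methoxy-3-methylphenyl}-3,7,11,15-tetramethylhexadeca-2,6,13-triene-5,12,15-triol | COc1c(C)cc(O[Si](C)(C)C(C)(C)C)cc1C/C=C(\C)CC(O)/C=C(\C)CCC[C@@H](C)C(O)/C=C/C(C)(C)O
F6 | step 10 | (2E,6E,11R,13E)-1-{5-[(tert-butyldimethylsilyl)oxy]-2-methoxy-3-methylphenyl}-15-hydroxy-3,7,11,15-tetramethylhexadeca-2,6,13-triene-5,12-dione | COc1c(C)cc(O[Si](C)(C)C(C)(C)C)cc1C/C=C(\C)CC(=O)/C=C(\C)CCC[C@@H](C)C(=O)/C=C/C(C)(C)O
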